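**Assumptions (one line each).** Lactone numbering is O1, C2(=O), C3(OH), C4, C5. The target SMILES decodes as (3R,4R): the two benzyl groups are trans and the 3‑OH is cis to the 4‑benzyl. The (S)-diarylprolinol catalyst is assumed to show L‑proline-like facial selectivity; if the sense is opposite, the (R)-catalyst is used.

## Retrosynthetic overview

1. Target 11 comes from global O‑debenzylation of its bis(benzyl ether) 10.
2. The C3–CH2Ar bond and the C3 quaternary carbinol come from a new Lewis-acid SN1 benzylation of the ene‑diol bis(silyl ether) 9 with benzylic bromide 8, anti to the C4 substituent.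
3. Compound 9 comes from α‑hydroxy lactone 6, whose C3 configuration is irrelevant because it is planarised.
4. The lactone (the only ring formed) comes from reduction/lactonisation of aldol adduct 5; the C3–C4 bond and the C4 stereocentre come from an organocatalytic cross-aldol of aldehyde 3 with ethyl glyoxylate 4.
5. Aldehyde 3 comes from dihydroconiferyl alcohol 1; bromide 8 comes from O‑benzylvanillyl alcohol 7.

## Route

**Step 1**
Reactants: 1, dihydroconiferyl alcohol [4-(3-hydroxypropyl)-2-methoxyphenol]
Product: 2, 3-[4-(benzyloxy)-3-methoxyphenyl]propan-1-ol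
Conditions: BnBr (1.1 equiv), K2CO3, acetone, reflux
Reagents that add atoms: benzyl bromide, BrCc1ccccc1
Why: Williamson etherification; K2CO3 deprotonates only the phenol (pKa ≈ 10), so the primary alcohol is untouched.

**Step 2**
Reactants: 2, 3-[4-(benzyloxy)-3-methoxyphenyl]propan-1-ol
Product: 3, 3-[4-(benzyloxy)-3-methoxyphenyl]propanal
Conditions: TEMPO (10 mol %), PhI(OAc)2, CH2Cl2, rt
Reagents that add atoms: none
Why: TEMPO/oxoammonium oxidation stops at the aldehyde and tolerates the aryl ethers.

**Step 3**
Reactants: 3, 3-[4-(benzyloxy)-3-methoxyphenyl]propanal; 4, ethyl glyoxylate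
Product: 5, ethyl (2R,3S)-4-[4-(benzyloxy)-3-methoxyphenyl]-3-formyl-2-hydroxybutanoate (anti)
Conditions: 4 (polymeric form in toluene, 1.5 equiv), (S)-α,α-bis[3,5-bis(trifluoromethyl)phenyl]prolinol (10 mol %), MeCN, H2O (3 equiv), rt; crude used directly
Reagents that add atoms: none (all heavy atoms come from 3 and 4)
Why: Diarylprolinol-catalysed enamine cross-aldol of an aldehyde with ethyl glyoxylate; the (E)-enamine of 3 attacks glyoxylate hydrogen-bonded to the catalyst OH, setting the formyl-bearing carbon as S (it becomes C4‑R of the lactone), while the anti carbinol centre is inconsequential because it is planarised in step 6.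

**Step 4**
Reactants: 5, ethyl (2R,3S)-4-[4-(benzyloxy)-3-methoxyphenyl]-3-formyl-2-hydroxybutanoate
Product: 6, (3R,4R)-4-[4-(benzyloxy)-3-methoxybenzyl]-3-hydroxydihydrofuran-2(3H)-one (cis major; the C3 epimer is equally usable)
Conditions: NaBH4, EtOH, −20 °C; then TsOH·H2O (cat.), CH2Cl2, rt
Reagents that add atoms: none
Why: Chemoselective aldehyde reduction at low temperature (before the α-formyl centre can epimerise), then acid-catalysed γ-lactonisation with loss of EtOH closes the only ring; C4 is no longer enolisable after this step.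

**Step 5**
Reactants: 7, 4-(benzyloxy)-3-methoxybenzyl alcohol
Product: 8, 4-(benzyloxy)-3-methoxybenzyl bromide
Conditions: PBr3, Et2O, 0 °C; used at once
Reagents that add atoms: phosphorus tribromide, BrP(Br)Br
Why: Standard conversion of an electron-rich benzylic alcohol to the bromide via the bromophosphite.

**Step 6**
Reactants: 6, (3R,4R)-4-[4-(benzyloxy)-3-methoxybenzyl]-3-hydroxydihydrofuran-2(3H)-one
Product: 9, (4R)-4-[4-(benzyloxy)-3-methoxybenzyl]-2,3-bis(trimethylsilyloxy)-4,5-dihydrofuran
Conditions: TMSCl (3 equiv), LiHMDS (2.4 equiv), THF, −78 → 0 °C; concentrate, pentane, filter; crude used directly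
Reagents that add atoms: chlorotrimethylsilane, C[Si](C)(C)Cl
Why: Alkoxide/lactone-enolate formation and double O‑silylation gives the cyclic ene‑diol bis(silyl ether), a neutral dianion equivalent; both C3 epimers of 6 converge on 9, and the non-acidic C4 centre is untouched.

**Step 7 (new reaction)**
Reactants: 9, (4R)-4-[4-(benzyloxy)-3-methoxybenzyl]-2,3-bis(trimethylsilyloxy)-4,5-dihydrofuran; 8, 4-(benzyloxy)-3-methoxybenzyl bromide
Product: 10, (3R,4R)-3,4-bis[4-(benzyloxy)-3-methoxybenzyl]-3-hydroxydihydrofuran-2(3H)-one
Conditions: 8 (1.2 equiv), ZnBr2 (20 mol %), CH2Cl2, −40 → 0 °C; then 1 M HCl, THF, rt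
Reagents that add atoms: none (the TMS groups are lost; all heavy atoms come from 9 and 8)
Why: Proposed new method: ZnBr2 ionises the p‑alkoxybenzyl bromide to a contact ion pair, which the ene‑diol bis(silyl ether) captures at C3 (the only site giving a stabilised 2‑siloxy dioxocarbenium ion) on the face anti to the C4 benzyl group, so the new C3–CH2Ar is trans to C4–CH2Ar and the C3–O is cis (3R); bromide then removes the silyl group to regenerate ZnBr2, and acid work-up cleaves the tertiary O‑TMS. The closest known reaction types are the Lewis-acid (Mukaiyama-type) SN1 α‑alkylation of silyl enol ethers and ketene acetals with SN1-active halides, and the trans-selective alkylation of β‑substituted butyrolactone enolates; to my knowledge neither has been applied to a 2,3‑bis(siloxy)dihydrofuran to build an oxygenated quaternary centre.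

**Step 8**
Reactants: 10, (3R,4R)-3,4-bis[4-(benzyloxy)-3-methoxybenzyl]-3-hydroxydihydrofuran-2(3H)-one
Product: 11, (+)-nortrachelogenin, (3R,4R)-3-hydroxy-3,4-bis(4-hydroxy-3-methoxybenzyl)dihydrofuran-2(3H)-one
Conditions: H2 (1 atm), 10% Pd/C, EtOAc–EtOH, rt
Reagents that add atoms: none
Why: Pd-catalysed hydrogenolysis removes both aryl benzyl ethers; the lactone, the non-benzylic tertiary alcohol and both stereocentres are inert.

## Compound list

1 | dihydroconiferyl alcohol, 4-(3-hydroxypropyl)-2-methoxyphenol | COc1cc(CCCO)ccc1O | starting material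
2 | 3-[4-(benzyloxy)-3-methoxyphenyl]propan-1-ol | COc1cc(CCCO)ccc1OCc1ccccc1 | intermediate
3 | 3-[4-(benzyloxy)-3-methoxyphenyl]propanal | COc1cc(CCC=O)ccc1OCc1ccccc1 | intermediate
4 | ethyl glyoxylate | CCOC(=O)C=O | starting material
5 | ethyl (2R,3S)-4-[4-(benzyloxy)-3-methoxyphenyl]-3-formyl-2-hydroxybutanoate | CCOC(=O)[C@H](O)[C@@H](C=O)Cc1ccc(OCc2ccccc2)c(OC)c1 | intermediate
6 | (3R,4R)-4-[4-(benzyloxy)-3-methoxybenzyl]-3-hydroxydihydrofuran-2(3H)-one | COc1cc(C[C@@H]2COC(=O)[C@@H]2O)ccc1OCc1ccccc1 | intermediate
7 | 4-(benzyloxy)-3-methoxybenzyl alcohol | COc1cc(CO)ccc1OCc1ccccc1 | starting material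
8 | 4-(benzyloxy)-3-methoxybenzyl bromide | COc1cc(CBr)ccc1OCc1ccccc1 | intermediate
9 | (4R)-4-[4-(benzyloxy)-3-methoxybenzyl]-2,3-bis(trimethylsilyloxy)-4,5-dihydrofuran | COc1cc(C[C@@H]2COC(O[Si](C)(C)C)=C2O[Si](C)(C)C)ccc1OCc1ccccc1 | intermediate
10 | (3R,4R)-3,4-bis[4-(benzyloxy)-3-methoxybenzyl]-3-hydroxydihydrofuran-2(3H)-one | COc1cc(C[C@@H]2COC(=O)[C@@]2(O)Cc2ccc(OCc3ccccc3)c(OC)c2)ccc1OCc1ccccc1 | intermediate
11 | (+)-nortrachelogenin, (3R,4R)-3-hydroxy-3,4-bis(4-hydroxy-3-methoxybenzyl)dihydrofuran-2(3H)-one | COc1cc(C[C@@H]2COC(=O)[C@@]2(O)Cc2ccc(O)c(OC)c2)ccc1O | target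

## Summary

Total step count: 8. Longest linear sequence: 7 (steps 1, 2, 3, 4, 6, 7, 8).

**Three steps most likely to fail, with fallbacks**

1. **Step 7 (proposed new SN1 benzylation).** Risks are incomplete ionisation of 8, Friedel–Crafts self-benzylation, protodesilylation of 9, or eroded facial selectivity. Fallback (known chemistry): drop the silyl/Lewis-acid manifold and benzylate the lithium alkoxide–enolate (dianion) of 6 directly with 8 (LiHMDS 2.4 equiv, THF–DMPU, −78 → −30 °C). This is the established SN2 route to trans‑α,β‑dibenzyl‑α‑hydroxy lactones and uses the same anti-to-C4 facial bias.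

2. **Step 3 (organocatalytic cross-aldol).** Risks are self-aldol of 3, insufficient ee, or epimerisation of the α‑formyl centre. Fallback: set C4 by asymmetric hydrogenation instead. Stobbe condensation of O‑benzylvanillin with diethyl succinate, Rh–bisphosphine hydrogenation of the arylidene-succinate half-ester, and chemoselective ester reduction/lactonisation give (S)-4-[4-(benzyloxy)-3-methoxybenzyl]dihydrofuran-2(3H)-one. Enolate hydroxylation (LiHMDS, then MoOPH or a sulfonyl oxaziridine) then gives 6, whose C3 configuration is again irrelevant.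

3. **Step 4 (reduction/lactonisation).** Risks are epimerisation of 5 under basic borohydride conditions or over-reduction of the α‑hydroxy ester. Fallback: change the redox sequence. Pinnick oxidation of crude 5 gives the succinic half-ester, BH3·THF reduces the free acid selectively over the ester, and acid lactonisation gives 6, avoiding basic hydride on the aldehyde.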